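**Strategy.** Everything rests on cutting the C5–C6 bond at the exact midpoint of the unbranched decamethylene chain (C1–C10) that links the acetylresorcinol ring to the terminal phenyl ring. Both halves then end in an unactivated primary CH2 radical, each available by decarboxylation of a 6-arylhexanoic acid. The key step is therefore a nickel-electrocatalytic doubly decarboxylative C(sp3)–C(sp3) cross-coupling: 6-(3,5-dimethoxyphenyl)hexanoic acid and 6-phenylhexanoic acid are activated together in the flask as N-hydroxyphthalimide esters and joined at the cathode in one operation, which spares the oxidation-prone dimethoxyarene. Regioselective Friedel–Crafts acetylation and O-demethylation then complete the 2-acetyl-3,5-dihydroxyphenyl ring.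

Key step: step 2

Remark: the target has no stereocentre and no stereogenic double bond. It is achiral, so it is its own single stereoisomer and no step needs stereocontrol.

**Step 1**
Reactants: 1 3,5-dimethoxyphenylmagnesium chloride (commercial THF solution); 2 6-bromohexanoic acid
Product: 4 6-(3,5-dimethoxyphenyl)hexanoic acid, via chloromagnesium 6-bromohexanoate 3 (not isolated)
Conditions: 2, i-PrMgCl (1.0 equiv), THF, −20 °C; then 1 (1.3 equiv), Li2CuCl4 (3 mol %), THF/NMP, −10 °C → rt; 1 M HCl work-up
Reagents that add atoms: none
Why: Copper-catalysed Kochi-type sp2–sp3 Grignard cross-coupling, in which the aryl copper species from 1 displaces the primary bromide of 3 while the halomagnesium carboxylate resists Grignard addition at low temperature, so the acid needs no protecting group.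

**Step 2**
Reactants: 4 6-(3,5-dimethoxyphenyl)hexanoic acid (1.0 equiv); 5 6-phenylhexanoic acid (3.0 equiv); 6 N-hydroxyphthalimide (4.0 equiv)
Product: 9 1,3-dimethoxy-5-(10-phenyldecyl)benzene, via dimethoxyphenylhexanoate NHPI ester 7 (not isolated), via phenylhexanoate NHPI ester 8 (not isolated)
Conditions: DIC (4.0 equiv), DMAP (5 mol %), CH2Cl2, rt, then solvent switch; NiCl2·6H2O (20 mol %), 2,2′:6′,2″-terpyridine (20 mol %), AgNO3 (0.3 equiv), NMP, (+)Mg/(−)RVC, undivided cell, constant current, rt; dilute HCl work-up
Reagents that add atoms: none
Why: Each N-hydroxyphthalimide ester accepts one electron (from cathodically generated low-valent Ni–terpyridine or the silver-modified cathode) and fragments to phthalimide anion, CO2 and a primary alkyl radical; nickel captures the 5-(3,5-dimethoxyphenyl)pentyl and 5-phenylpentyl radicals in turn, and reductive elimination from the dialkylnickel species forges the C5–C6 bond of the decamethylene chain. The closest known reaction type is the Ni-electrocatalytic doubly decarboxylative C(sp3)–C(sp3) cross-coupling of redox-active esters formed in situ, the reductive counterpart of a mixed Kolbe electrolysis. No ring is closed and no stereocentre is created, since both coupling carbons are unsubstituted CH2 groups. The selectivity needed is cross- over homo-coupling of two electronically near-identical primary radicals; it is secured statistically by the three-fold excess of the cheap partner 5, and the two methoxy groups of 9 should allow its separation by polarity from the hydrocarbon homodimer of the excess partner. Chemoselectivity is secured by working at the cathode, where the electron-rich dimethoxyarene, which an anodic Kolbe coupling would endanger, is inert.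

**Step 3**
Reactants: 9 1,3-dimethoxy-5-(10-phenyldecyl)benzene
Product: 10 1-[2,4-dimethoxy-6-(10-phenyldecyl)phenyl]ethanone
Conditions: AcCl (1.2 equiv), AlCl3 (1.3 equiv), CH2Cl2, −10 → 0 °C; ice/1 M HCl quench
Reagents that add atoms: acetyl chloride, CC(=O)Cl
Why: Friedel–Crafts acylation, in which the acylium ion should attack the ring position para to one methoxy group and ortho to the chain rather than the doubly flanked position between the two methoxy groups, while the unactivated monoalkylphenyl ring is far less nucleophilic.

**Step 4**
Reactants: 10 1-[2,4-dimethoxy-6-(10-phenyldecyl)phenyl]ethanone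
Product: 11 1-[2,4-dihydroxy-6-(10-phenyldecyl)phenyl]ethanone (target)
Conditions: BBr3 (4 equiv), CH2Cl2, −78 °C → rt; ice-water quench
Reagents that add atoms: none
Why: BBr3 aryl methyl ether cleavage (Lewis-acid complexation, then bromide SN2 at the O-methyl carbon), assisted at the ortho ether by chelation to the acetyl group and leaving the ketone, the chain and the phenyl ring untouched.

**Compound list**
1 | 3,5-dimethoxyphenylmagnesium chloride | COc1cc(OC)cc([Mg]Cl)c1 | starting material
2 | 6-bromohexanoic acid | OC(=O)CCCCCBr | starting material
3 | chloromagnesium 6-bromohexanoate (not isolated) | BrCCCCCC(=O)O[Mg]Cl | intermediate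
4 | 6-(3,5-dimethoxyphenyl)hexanoic acid | COc1cc(CCCCCC(=O)O)cc(OC)c1 | intermediate
5 | 6-phenylhexanoic acid | OC(=O)CCCCCc1ccccc1 | starting material
6 | N-hydroxyphthalimide | ON1C(=O)c2ccccc2C1=O | starting material
7 | 1,3-dioxoisoindolin-2-yl 6-(3,5-dimethoxyphenyl)hexanoate (not isolated) | COc1cc(CCCCCC(=O)ON2C(=O)c3ccccc3C2=O)cc(OC)c1 | intermediate
8 | 1,3-dioxoisoindolin-2-yl 6-phenylhexanoate (not isolated) | O=C(CCCCCc1ccccc1)ON1C(=O)c2ccccc2C1=O | intermediate
9 | 1,3-dimethoxy-5-(10-phenyldecyl)benzene | COc1cc(CCCCCCCCCCc2ccccc2)cc(OC)c1 | intermediate
10 | 1-[2,4-dimethoxy-6-(10-phenyldecyl)phenyl]ethanone | CC(=O)c1c(OC)cc(OC)cc1CCCCCCCCCCc1ccccc1 | intermediate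
11 | 1-[2,4-dihydroxy-6-(10-phenyldecyl)phenyl]ethanone | CC(=O)c1c(O)cc(O)cc1CCCCCCCCCCc1ccccc1 | target

**Total step count:** 4
**Longest linear sequence:** 4 steps (1 + 2 → 4 → 9 → 10 → 11)

**Steps most likely to fail**

Step 2 (key step). Homo-coupling and premature reduction of the alkyl radicals to alkanes may erode the cross-coupling, and incomplete activation in the flask may leave free acid that does not couple. The fallback sets out from 4 and comes back at 9. Acid 4 is converted with N-hydroxyphthalimide 6 and DIC into ester 7, which is now isolated. Commercial (5-bromopentyl)benzene F1 is turned with Mg in THF into (5-phenylpentyl)magnesium bromide F2 and, with ZnCl2 (0.5 equiv), into bis(5-phenylpentyl)zinc F3. A nickel-catalysed decarboxylative alkyl–alkyl Negishi-type coupling of 7 with F3 (NiCl2·glyme, 4,4′-di-tert-butyl-2,2′-bipyridine, THF/DMF, rt) should then form the same C5–C6 bond from one electrophile and one nucleophile, without a statistical partner.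

Step 1. Coupling of the aryl Grignard with the sparingly soluble magnesium carboxylate may be slow, so that biaryl homo-coupling or addition of the Grignard to the carboxylate competes.

Step 3. Regiocontrol may be lost through acylation between the two methoxy groups, and AlCl3 may cause over-acylation or partial ether cleavage; an ortho-demethylated by-product would converge in step 4, a regioisomer would not. The fallback sets out from 9 and comes back at 10. Vilsmeier–Haack formylation (POCl3, DMF, 0 → 60 °C; aqueous NaOAc), which is milder and strongly para-directed, should give 2,4-dimethoxy-6-(10-phenyldecyl)benzaldehyde F4. Addition of MeMgBr (THF, 0 °C) gives racemic 1-[2,4-dimethoxy-6-(10-phenyldecyl)phenyl]ethanol F5, and oxidation with MnO2 (CH2Cl2, rt) removes the transient stereocentre and gives 10.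

**Further compounds**
F1 | step 2 | (5-bromopentyl)benzene (purchased) | BrCCCCCc1ccccc1
F2 | step 2 | (5-phenylpentyl)magnesium bromide | Br[Mg]CCCCCc1ccccc1
F3 | step 2 | bis(5-phenylpentyl)zinc | c1ccccc1CCCCC[Zn]CCCCCc1ccccc1
F4 | step 3 | 2,4-dimethoxy-6-(10-phenyldecyl)benzaldehyde | O=Cc1c(OC)cc(OC)cc1CCCCCCCCCCc1ccccc1
F5 | step 3 | rac-1-[2,4-dimethoxy-6-(10-phenyldecyl)phenyl]ethanol | CC(O)c1c(OC)cc(OC)cc1CCCCCCCCCCc1ccccc1
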